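The plan rests on cutting the Ch–Ci edge of the cyclopropane (Ch–Ci–Cj). This edge is shared with the five-membered ring Cf–Cg–Ch–Ci–Ca of the nortricyclane. In the open form both ends are electrophilic: Ch is an aldehyde carbon and Ci is the β-carbon of the Ck–Cj–Ci enone, so the bond is made reductively. One SmI2 step closes that ring, turns a hydrindenone into a norbornanone, and sets Ch (exo OH), Ci and Cj. Enolate displacement at Ch then closes Ch–Cj. The precursor is a cis-fused 2-methylhydrindenone with a CH2CHO arm on Cf, the Ca carboxyl locked to the Cc oxygen as a γ-lactone, and Cd–OTBS in place.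

Key step: step 9

**Atom labels**
- Ca is the quaternary carbon bearing the acetoxymethyl group; its exocyclic carbon is Cm.
- Round the six-membered ring from Ca: Cb (CH2), Cc (CHOH), Cd (CHOAc), Ce (CMe2), Cf (quaternary cage apex).
- Cg is the cage CH2 on Cf.
- Ch, Ci and Cj are the cyclopropane carbons bonded to Cg, Ca and Ck respectively; Cj carries CH3.
- Ck is the cage CHOAc between Cj and Cf.
- α is the side of the Ca–Cf bond on which Cm stands. Cg, Cc–O and Cd–O of the target are also α. Ci and Ck (seen from the six-membered ring) and Cb and Ce (seen from the five-membered ring) are β.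

**Design points**
- The CMe2-terminated diene is used as its 2-silyloxy derivative. This makes it reactive enough and delivers Cc at the ketone level, so the Cc and Cd oxygens are introduced one after the other and are differentiated from the start.
- Absolute configuration enters in step 2. All later centres are relayed from Ca and Cf.
- In 15, Cm is tied to Cc–O. Cm stands syn to the new Cg–Ch bridge, right beside the exo oxygen formed in step 9, and an open-chain ester there could capture that oxygen.
- After step 11 no electron-transfer reductant is used, because 18 is a cyclopropyl ketone held in the bisected geometry.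

**Assumptions**
- The (R)-prolinol-derived catalyst of step 2 is taken to give the drawn antipode of 4. If the first run shows the opposite sense, the equally available (S)-catalyst is used and nothing else changes.
- The Cj epimers of 5 and 16 are drawn as the expected ones. Either serves, since Cj is enolised in the following step.

Step 1
Reactants: 1 mesityl oxide
Product: 2 silyloxydiene
Conditions: TBSOTf, Et3N, Et2O, 0 °C
Reagents that add atoms: tert-butyldimethylsilyl triflate, CC(C)(C)[Si](C)(C)OS(=O)(=O)C(F)(F)F
Why: Soft enolisation of an enone, in which O-silylation followed by loss of an α′-methyl proton to the amine gives the cross-conjugated 2-silyloxydiene, and no stereocentre is created.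

Step 2
Reactants: 2 silyloxydiene; 3 methyl 3-oxocyclopent-1-ene-1-carboxylate
Product: 4 cis-hydrindanone adduct
Conditions: (R)-diphenylprolinol-derived B-(o-tolyl)oxazaborolidine (20 mol %), Tf2NH (18 mol %), CH2Cl2, −78 → −20 °C
Reagents that add atoms: none
Why: Catalytic enantioselective Diels–Alder reaction of a 2-silyloxydiene with a cyclic enone (strongly asynchronous, Mukaiyama–Michael-like), in which the boron cation binds the more basic ketone oxygen so that the nucleophilic CH2 terminus bonds to Ca (β to Ck=O) and the CMe2 terminus to Cf, suprafacial addition makes the ring fusion cis, the aryl shield of the catalyst selects the face and thereby the absolute configuration of Ca and Cf, and the 2-silyloxy group supplies the HOMO energy and s-cis population that a bare 4,4-dimethyl diene lacks.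

Step 3
Reactants: 4 cis-hydrindanone adduct
Product: 5 Cj-methyl ketone
Conditions: LDA, THF, −78 °C; MeI
Reagents that add atoms: iodomethane, CI
Why: Kinetic enolate alkylation, in which LDA takes a proton from the open Cj methylene rather than the neopentyl Cf–H, the ester has no α-hydrogen and the TBS enol ether is inert to base, and MeI enters on the α-face away from the six-membered ring, a centre that becomes sp2 in step 4.

Step 4
Reactants: 5 Cj-methyl ketone
Product: 7 hydrindenone enol ether, via TMS enol ether 6 (not isolated)
Conditions: TMSOTf, Et3N, CH2Cl2, 0 °C → rt; then Pd(OAc)2 (1.05 equiv), MeCN, rt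
Reagents that add atoms: trimethylsilyl triflate, C[Si](C)(C)OS(=O)(=O)C(F)(F)F (its silyl group is present in 6 only)
Why: Saegusa–Ito oxidation, in which equilibrating silylation enolises toward Cj because a Ck=Cf double bond would be wedged between two quaternary carbons, Pd(II) engages the TMS enol ether and β-hydride elimination of a ring Ci–H gives the endocyclic 2-methylcyclopentenone, while the TBS enol ether is spared since its carbon Cd is neopentyl and a palladium enolate there would have no β-hydrogen.

Step 5
Reactants: 7 hydrindenone enol ether
Product: 9 α-silyloxy ketone, via silyloxy epoxide 8 (not isolated)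
Conditions: m-CPBA, CH2Cl2, −15 → 0 °C
Reagents that add atoms: 3-chloroperbenzoic acid, O=C(OO)c1cccc(Cl)c1
Why: Rubottom oxidation, in which the peracid picks the only electron-rich alkene and approaches the convex α-face of the cis-hydrindenone (the side of the small Cf–H, the β-face being covered by the five-membered ring and a pseudoaxial Ce methyl), and the silyloxy epoxide opens with 1,4-silyl shift to leave OTBS α on Cd and a ketone at Cc.

Step 6
Reactants: 9 α-silyloxy ketone
Product: 11 lactone enone, via hydroxy ester 10 (not isolated)
Conditions: NaBH4, MeOH–CH2Cl2, −78 → −40 °C; then PPTS (cat.), PhMe, 60 °C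
Reagents that add atoms: none
Why: Chemoselective borohydride reduction (a saturated α-oxy cyclohexanone reacts faster than the hindered conjugated Ck=O at low temperature), in which the α-face of Cc=O is closed by the syn-axial Cm on Ca and a methyl on Ce so that hydride enters from the β-face, and the resulting α (axial) hydroxyl lies 1,3-cis to the ester and lactonises with loss of methanol.

Step 7
Reactants: 11 lactone enone; 12 allyl bromide
Product: 13 Cf-allyl lactone enone
Conditions: KHMDS, THF, −78 → 0 °C; allyl bromide
Reagents that add atoms: none
Why: α′-Alkylation of the cross-conjugated potassium dienolate (Cf–H is the only acidic proton), in which the allyl group bonds on the α-face because β-attack would build a trans-fused cyclopentenone whose ring torsion a planar enone cannot accommodate, so the quaternary Cf is set with Cg cis to Cm.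

Step 8
Reactants: 13 Cf-allyl lactone enone
Product: 15 aldehyde precursor, via ozonide 14 (not isolated)
Conditions: O3, CH2Cl2, −78 °C (Sudan III end point); PPh3, −78 °C → rt
Reagents that add atoms: ozone, [O-][O+]=O
Why: Ozonolysis with reductive work-up, in which the monosubstituted alkene is the only electron-rich π-bond left (the enone is deactivated and trisubstituted), so titration to a dye end point cleaves it alone to the CH2CHO arm.

Step 9
Reactants: 15 aldehyde precursor
Product: 16 exo-hydroxy norbornanone
Conditions: SmI2 (2.5 equiv), t-BuOH (2.5 equiv), THF (0.01 M), −78 → 0 °C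
Reagents that add atoms: none
Why: SmI2 gives one electron to the aldehyde, the Sm(III)-bound ketyl at Ch adds as a nucleophilic radical to the electron-poor β-carbon Ci of the Ck–Cj–Ci enone, and a second electron turns the Cj radical into a samarium enolate that t-BuOH protonates; this is the established SmI2 ketyl–olefin (aldehyde–enone) reductive cyclisation, here a polarity-matched version of the cyclopent-3-enylethyl to 2-norbornyl radical closure. The one ring closed, Cf–Cg–Ch–Ci–Ca, forms in the 5-exo-trig mode (Cj stays outside it), which turns the hydrindenone into a bicyclo[2.2.1]heptan-2-one with Ca as the one-carbon bridge. Ci is fixed by the tether, since the arm stands on the α-face of Cf and can reach only that face of Ci. Ch is set by the usual anti arrangement of the O–Sm bond and the developing enolate (dipole repulsion and the bulk of ligated samarium keep the oxygen out of the endo pocket under Cj and Ck, and the nearby lactone carbonyl can chelate the metal), so the hydroxyl ends exo, while Cj is protonated from the endo side because Cb and a Ce methyl cover the exo side, a centre that step 11 erases anyway. The step needs C–C bond formation to outrun protonation or further reduction of either π-system and intermolecular pinacol coupling; the closeness of Ch and Ci in the cis-fused, lactone-locked scaffold, high dilution, low temperature and a weak proton source should secure this, and the γ-lactone and silyl ether are inert to SmI2 in the absence of water or amine. Because Cm already belongs to an unstrained γ-lactone, the new exo alkoxide beside it has no driving force to acylate itself and stays free for step 10.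

Step 10
Reactants: 16 exo-hydroxy norbornanone
Product: 17 exo-mesylate
Conditions: MsCl, Et3N, CH2Cl2, 0 °C
Reagents that add atoms: methanesulfonyl chloride, CS(=O)(=O)Cl
Why: Sulfonylation of a secondary alcohol, in which the C–O bond is not touched so the exo configuration at Ch is retained.

Step 11
Reactants: 17 exo-mesylate
Product: 18 nortricyclanone
Conditions: KHMDS, THF, −78 °C → rt
Reagents that add atoms: none
Why: Intramolecular enolate alkylation (3-exo-tet, the classical closure of 5-exo-sulfonyloxynorbornan-2-ones to nortricyclanones), in which the endo lobe of the Cj enolate lies directly behind the exo C–OMs bond so that Ch is inverted, Ch–Cj forms and Cj becomes the methyl-bearing quaternary cyclopropane carbon, while the lactone has no α-hydrogen and the amide base is non-nucleophilic.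

Step 12
Reactants: 18 nortricyclanone
Product: 19 nortricyclanol
Conditions: Al(Oi-Pr)3 (3 equiv), i-PrOH–PhMe, reflux, closed system (acetone retained), prolonged
Reagents that add atoms: none
Why: Meerwein–Ponndorf–Verley reduction under equilibrating conditions, in which reversible hydride transfer lets the bulky aluminium alkoxide settle in the roomier sector between Ck and Cg with the Ck–H facing Cb, whereas irreversible hydrides would enter from that open sector and give the epimer, and electron-transfer reductants are excluded because the ketyl of this bisected cyclopropyl ketone would cleave Cj–Ch or Cj–Ci.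

Step 13
Reactants: 19 nortricyclanol
Product: 20 triol
Conditions: LiAlH4, THF, 0 °C → rt
Reagents that add atoms: none
Why: Hydride reduction of the γ-lactone to the primary Cm–OH and the secondary Cc–OH, which leaves the silyl ether, the cyclopropane and every stereocentre untouched.

Step 14
Reactants: 20 triol
Product: 21 diacetate
Conditions: Ac2O (2.5 equiv), Et3N, DMAP (cat.), CH2Cl2, 0 °C → rt
Reagents that add atoms: acetic anhydride, CC(=O)OC(C)=O
Why: DMAP-catalysed acylation, which should take the primary Cm–OH and the outward-pointing Ck–OH while Cc–OH, axial between the axial CH2O group on Ca, the axial methyl on Ce and the neighbouring OTBS, stays free.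

Step 15
Reactants: 21 diacetate
Product: 22 diol diacetate
Conditions: HF·pyridine, THF, 0 °C → rt
Reagents that add atoms: none
Why: Fluoride-mediated desilylation in a mildly acidic medium, which leaves both acetates (including the cyclopropylcarbinyl one) in place and does not promote acyl migration.

Step 16
Reactants: 22 diol diacetate
Product: 23 target CNP0111873.1
Conditions: Ac2O (1.2 equiv), pyridine, 0 °C → rt
Reagents that add atoms: acetic anhydride, CC(=O)OC(C)=O
Why: Selective acylation of a cis-1,2-diol, in which the equatorial Cd–OH reacts and the axial Cc–OH, flanked by two syn-axial carbon substituents as in the A-ring 2β,3β-diols of 4,4-dimethyl terpenoids, does not, the equatorial acetate also being the isomer favoured by any acyl migration.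

**Compound list**

1 | mesityl oxide (4-methylpent-3-en-2-one) | CC(=O)C=C(C)C | starting material
2 | silyloxydiene: 2-(tert-butyldimethylsilyloxy)-4-methylpenta-1,3-diene | C=C(O[Si](C)(C)C(C)(C)C)C=C(C)C | intermediate
3 | methyl 3-oxocyclopent-1-ene-1-carboxylate | COC(=O)C1=CC(=O)CC1 | starting material
4 | cis-hydrindanone adduct: CO2Me on Ca and H on Cf both α, Cc(OTBS)=Cd enol ether, CMe2 (Ce) next to Cf, ketone at Ck | COC(=O)[C@]12CC(O[Si](C)(C)C(C)(C)C)=CC(C)(C)[C@H]1C(=O)CC2 | intermediate
5 | Cj-methyl ketone: as 4 with an α-methyl on Cj | COC(=O)[C@]12CC(O[Si](C)(C)C(C)(C)C)=CC(C)(C)[C@H]1C(=O)[C@H](C)C2 | intermediate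
6 | TMS enol ether: Ck(OTMS)=Cj(CH3) derivative of 5 | COC(=O)[C@]12CC(O[Si](C)(C)C(C)(C)C)=CC(C)(C)[C@H]1C(O[Si](C)(C)C)=C(C)C2 | intermediate (not isolated)
7 | hydrindenone enol ether: Ck(=O)–Cj(CH3)=Ci enone, Cf–H α, TBS enol ether retained | COC(=O)[C@]12CC(O[Si](C)(C)C(C)(C)C)=CC(C)(C)[C@H]1C(=O)C(C)=C2 | intermediate
8 | silyloxy epoxide: α-epoxide across Cc–Cd, OTBS on Cc | COC(=O)[C@]12C[C@]3(O[Si](C)(C)C(C)(C)C)O[C@@H]3C(C)(C)[C@H]1C(=O)C(C)=C2 | intermediate (not isolated)
9 | α-silyloxy ketone: Cc=O, Cd–OTBS α | COC(=O)[C@]12CC(=O)[C@H](O[Si](C)(C)C(C)(C)C)C(C)(C)[C@H]1C(=O)C(C)=C2 | intermediate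
10 | hydroxy ester: Cc–OH α, cis to Cd–OTBS and to CO2Me | COC(=O)[C@]12C[C@H](O)[C@H](O[Si](C)(C)C(C)(C)C)C(C)(C)[C@H]1C(=O)C(C)=C2 | intermediate (not isolated)
11 | lactone enone: γ-lactone Cm(=O)–O–Cc bridging the α-face, Cd–OTBS α, Cf–H α, 2-methylcyclopentenone | O=C4[C@]12C[C@H](O4)[C@H](O[Si](C)(C)C(C)(C)C)C(C)(C)[C@H]1C(=O)C(C)=C2 | intermediate
12 | allyl bromide | C=CCBr | starting material
13 | Cf-allyl lactone enone: allyl α on quaternary Cf, ring fusion cis | O=C4[C@]12C[C@H](O4)[C@H](O[Si](C)(C)C(C)(C)C)C(C)(C)[C@@]1(CC=C)C(=O)C(C)=C2 | intermediate
14 | ozonide: 1,2,4-trioxolane at the end of the Cf arm (epimers at the trioxolane carbon) | O=C4[C@]12C[C@H](O4)[C@H](O[Si](C)(C)C(C)(C)C)C(C)(C)[C@@]1(CC5OCOO5)C(=O)C(C)=C2 | intermediate (not isolated)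
15 | aldehyde precursor (precursor of the key step): cis-hydrindenone with α-CH2CHO on Cf, lactone, Cd–OTBS | O=C4[C@]12C[C@H](O4)[C@H](O[Si](C)(C)C(C)(C)C)C(C)(C)[C@@]1(CC=O)C(=O)C(C)=C2 | intermediate
16 | exo-hydroxy norbornanone (product of the key step): bridgeheads Cf and Ci, Ca the one-carbon bridge, Ck=O, OH exo on Ch, CH3 exo on Cj, Cm syn to the Cg–Ch bridge, Cb syn to the Ck–Cj bridge | O=C4[C@]12C[C@H](O4)[C@H](O[Si](C)(C)C(C)(C)C)C(C)(C)[C@]13C[C@H](O)[C@H]2[C@H](C)C3=O | intermediate
17 | exo-mesylate of 16 | O=C4[C@]12C[C@H](O4)[C@H](O[Si](C)(C)C(C)(C)C)C(C)(C)[C@]13C[C@H](OS(C)(=O)=O)[C@H]2[C@H](C)C3=O | intermediate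
18 | nortricyclanone: cyclopropane Ch–Ci–Cj closed, ketone at Ck, lactone and OTBS retained | O=C4[C@]12C[C@H](O4)[C@H](O[Si](C)(C)C(C)(C)C)C(C)(C)[C@]13C[C@@H]1[C@H]2[C@]1(C)C3=O | intermediate
19 | nortricyclanol: Ck–OH pointing into the Ck/Cg sector, Ck–H toward Cb | O=C4[C@]12C[C@H](O4)[C@H](O[Si](C)(C)C(C)(C)C)C(C)(C)[C@]13C[C@@H]1[C@H]2[C@]1(C)[C@H]3O | intermediate
20 | triol: Cm–OH, Cc–OH (α, axial), Ck–OH free, Cd–OTBS | OC[C@]12C[C@H](O)[C@H](O[Si](C)(C)C(C)(C)C)C(C)(C)[C@]13C[C@@H]1[C@H]2[C@]1(C)[C@H]3O | intermediate
21 | diacetate: Cm–OAc, Ck–OAc, Cc–OH free, Cd–OTBS | CC(=O)OC[C@]12C[C@H](O)[C@H](O[Si](C)(C)C(C)(C)C)C(C)(C)[C@]13C[C@@H]1[C@H]2[C@]1(C)[C@H]3OC(C)=O | intermediate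
22 | diol diacetate: cis-α-diol at Cc and Cd, Cm–OAc, Ck–OAc | CC(=O)OC[C@]12C[C@H](O)[C@H](O)C(C)(C)[C@]13C[C@@H]1[C@H]2[C@]1(C)[C@H]3OC(C)=O | intermediate
23 | CNP0111873.1 | CC(=O)OC[C@]12C[C@H](O)[C@H](OC(C)=O)C(C)(C)[C@]13C[C@@H]1[C@H]2[C@]1(C)[C@H]3OC(C)=O | target

Total steps: 16. Longest linear sequence: 16 (1 → 23; 3 and 12 are bought).

**Steps most likely to fail**

**1. Step 9.**
- What may go wrong:
  - electron transfer to the enone followed by protonation (plain conjugate reduction);
  - closure of the resulting Cj enolate onto the aldehyde (reductive aldol, the wrong bond);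
  - intermolecular pinacol coupling;
  - turning of the ketyl oxygen into the endo pocket, which would leave an alcohol that cannot be displaced from behind.
- Fallback: it sets out from 15, returns at 18, and replaces steps 9–11. Both cyclopropane edges are made by dipolar cycloaddition and nitrogen extrusion instead of electron transfer. Condensation of the aldehyde with tosylhydrazine (MeOH, rt; the hindered conjugated ketone does not compete) gives the tosylhydrazone F1. NaH in warm toluene (aprotic Bamford–Stevens conditions) expels sulfinate to give the diazoalkane F2. Its nucleophilic carbon Ch adds to Ci, and its terminal nitrogen adds to Cj, both on the α-face of the electron-poor enone, giving the bridged 1-pyrazoline F3. Irradiation at 350 nm (or heating) extrudes nitrogen and collapses the diradical to 18.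

**2. Step 7.**
- What may go wrong: slow deprotonation of the buried Cf–H, alkylation on oxygen instead of on a carbon flanked by two quaternary centres, or erosion of facial selectivity.
- Fallback: it sets out from 11 and returns at 13. The potassium dienolate is deliberately steered to oxygen (KH, 18-crown-6, allyl tosylate, THF–DMPU) to give the allyl dienol ether F4. Heating in toluene (sealed tube) moves the allyl group from O to Cf by Claisen rearrangement. This concerted process tolerates fully substituted termini far better than an SN2 transition state. The same ring-strain argument directs the allyl group to the α-face.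

**3. Step 2.**
- What may go wrong: stalling after the first C–C bond (open Michael adduct), protodesilylation of the diene by the acidic catalyst, or insufficient facial discrimination with so hindered a diene.
- Fallback: it sets out from 2 and 3 and returns at 16. The cycloaddition is forced with a strong achiral mixed Lewis acid (AlBr3/AlMe3, toluene–CH2Cl2, 0 °C), a combination established for hindered 2-silyloxydienes and β-substituted cycloalkenones. Steps 3–9 are run on racemic material. Racemic 16 is esterified with (S)-2-methoxy-2-phenylacetic acid (DCC, DMAP) to the (S)-O-methylmandelate F5 and the diastereomeric mandelate F6 (from the antipode of 16), which are separated by chromatography or crystallisation. LiOH (THF–H2O) followed by acidification, which recloses any opened lactone, returns enantiopure 16 from F5.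

Further compounds
F1 | step 9 | tosylhydrazone of 15 | O=C4[C@]12C[C@H](O4)[C@H](O[Si](C)(C)C(C)(C)C)C(C)(C)[C@@]1(C/C=N/NS(=O)(=O)c3ccc(C)cc3)C(=O)C(C)=C2
F2 | step 9 | diazoalkane (Ch=N2) | O=C4[C@]12C[C@H](O4)[C@H](O[Si](C)(C)C(C)(C)C)C(C)(C)[C@@]1(CC=[N+]=[N-])C(=O)C(C)=C2
F3 | step 9 | bridged 1-pyrazoline (Ch–N=N–Cj on the endo side, Ch–Ci formed) | O=C4[C@]12C[C@H](O4)[C@H](O[Si](C)(C)C(C)(C)C)C(C)(C)[C@]13C[C@@H]5[C@H]2[C@@](C)(N=N5)C3=O
F4 | step 7 | allyl dienol ether of 11 | O=C4[C@]12C[C@H](O4)[C@H](O[Si](C)(C)C(C)(C)C)C(C)(C)C1=C(OCC=C)C(C)=C2
F5 | step 2 | (S)-O-methylmandelate of 16 | O=C4[C@]12C[C@H](O4)[C@H](O[Si](C)(C)C(C)(C)C)C(C)(C)[C@]13C[C@H](OC(=O)[C@@H](OC)c5ccccc5)[C@H]2[C@H](C)C3=O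
F6 | step 2 | (S)-O-methylmandelate of the antipode of 16 | O=C4[C@@]12C[C@@H](O4)[C@@H](O[Si](C)(C)C(C)(C)C)C(C)(C)[C@@]13C[C@@H](OC(=O)[C@@H](OC)c5ccccc5)[C@@H]2[C@@H](C)C3=O
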